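**Retrosynthetic overview**

1. The target comes from the 4β,6α,9α-triol 14 by selective C9 acetylation and C6 aroylation; 14 comes in one event from singlet-oxygen [4+2] addition to the C6=C7–C8=C9 diene of dienol 12, on the face opposite the C1 methyl group.
2. 12 comes from the bicyclic dienone 10 by deconjugative protonation at C5 and isopropyl addition at C4, both again anti to the C1 methyl group.
3. The seven-membered ring is formed second: intramolecular Horner–Wadsworth–Emmons closure of C5=C6, after hydroboration/Suzuki coupling has joined C9 to the C8(CH3)=C7–C6 unit.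
4. The five-membered ring is formed first, in the key step, through bonds C2–C3 and C1–C5: the dianion of dimethyl (2-oxopropyl)phosphonate supplies C3–C4–C5 and isoprene monoepoxide supplies C2, C1 with its CH3, C10 and C9; the second bond is a palladium-catalysed asymmetric allylic alkylation that sets C1.
5. Enabling feature: C1, the quaternary atom shared by both rings, carries CH3 and the C10–C9 arm of the seven-membered ring, so C2–C1(CH3)–C10–C9 is an isoprene unit with C1 as its tertiary allylic carbon; in the cyclopentane it stands 1,3 to the oxygenated C4, which is flanked by C3 and C5 like the carbonyl of an acetone 1,3-dianion.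

Key step: step 1

Remark: atoms are numbered as in the daucane skeleton (C1 quaternary ring-fusion carbon with CH3, C2 and C3 ring CH2, C4 the isopropyl carbinol carbon, C5 ring-fusion CH, C6 the aroyloxy carbon, C7=C8 the alkene with CH3 on C8, C9 the acetoxy carbon, C10 the CH2 next to C1); β is the face of the C1 methyl group; it is assumed that the (R,R)-ligand gives the (R)-configured ketophosphonate 4, otherwise its enantiomer is used.

**Route**

Step 1
Reactants: 1 dimethyl (2-oxopropyl)phosphonate; 2 2-methyl-2-vinyloxirane (racemic isoprene monoepoxide)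
Product: 4 dimethyl [(2R)-2-ethenyl-2-methyl-5-oxocyclopentyl]phosphonate (both epimers at the phosphorus-bearing carbon), via hydroxy ketophosphonate 3 (not isolated)
Conditions: NaH, THF, 0 °C; n-BuLi, −78 °C; 2, −78 → 0 °C; AcOH (2 equiv); then Pd2(dba)3·CHCl3 (2.5 mol %), (R,R)-N,N′-bis(2-diphenylphosphinobenzoyl)-1,2-diaminocyclohexane (7.5 mol %), Et3B, THF/CH2Cl2, 25–40 °C
Reagents that add atoms: none
Why: The γ-carbon of the phosphonate dianion opens epoxide 2 at its CH2 terminus (SN2, bond C2–C3), and after neutralisation the zerovalent palladium catalyst, helped by Et3B, ionises the tertiary allylic alcohol of 3 to a π-allyl complex over C1–C10–C9 that the β-ketophosphonate carbon C5 attacks at C1 (bond C1–C5). The closest known reactions are the γ-alkylation of β-ketoester and β-ketophosphonate dianions by epoxides, the palladium-catalysed cyclisation of allylic derivatives of 3-oxoalkanoates to 2-acyl-3-vinylcyclopentanones (intramolecular Tsuji–Trost alkylation) and the palladium-catalysed asymmetric allylic alkylation of isoprene monoepoxide at its tertiary carbon. The five-membered ring closes in the 5-exo mode by attack of the soft carbon nucleophile on the tertiary terminus of the allyl unit; the seven-membered ring is not formed here. C1 is the only lasting stereocentre: both enantiomers of 3 give π-allyl complexes that interconvert through the unsubstituted terminus C9, and the chiral ligand selects the face that is attacked (dynamic kinetic asymmetric transformation), while C5 stays epimerisable and becomes planar in step 4. The step needs C- over O-alkylation and five- over seven-ring closure; O-alkylation is reversible under the palladium catalyst, and the short tether together with the higher cationic character of the tertiary terminus should direct the carbon nucleophile to C1.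

Step 2
Reactants: 5 but-2-yn-1-ol
Product: 6 (2Z)-3-iodobut-2-en-1-ol
Conditions: NaAlH2(OCH2CH2OCH3)2, THF, 0 °C → rt; then I2, −78 → 0 °C
Reagents that add atoms: iodine, II
Why: Hydroxyl-directed trans-hydroalumination of the propargylic alcohol places aluminium on C3 on the side of the CH2O group, and iodinolysis of the C–Al bond with retention gives the Z-iodide (known hydroalumination–iodination of 2-alkyn-1-ols); no stereocentre is formed.

Step 3
Reactants: 4 dimethyl [(2R)-2-ethenyl-2-methyl-5-oxocyclopentyl]phosphonate; 6 (2Z)-3-iodobut-2-en-1-ol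
Product: 8 dimethyl [(2S)-2-[(3Z)-5-hydroxy-3-methylpent-3-en-1-yl]-2-methyl-5-oxocyclopentyl]phosphonate, via pinacol boronate 7 (not isolated)
Conditions: pinacolborane, [Ir(cod)Cl]2 (1.5 mol %), dppe (3 mol %), CH2Cl2, rt; then 6, Pd(OAc)2 (5 mol %), RuPhos (10 mol %), K3PO4, toluene/H2O, 80 °C
Reagents that add atoms: none
Why: Iridium-catalysed anti-Markovnikov hydroboration of the vinyl group with pinacolborane tolerates the ketone, and the primary alkylboronate undergoes B-alkyl Suzuki–Miyaura coupling with the alkenyl iodide with retention of the Z geometry (bond C9–C8), while C1 is not touched.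

Step 4
Reactants: 8 dimethyl [(2S)-2-[(3Z)-5-hydroxy-3-methylpent-3-en-1-yl]-2-methyl-5-oxocyclopentyl]phosphonate
Product: 10 (8aS)-6,8a-dimethyl-2,7,8,8a-tetrahydroazulen-3(1H)-one, via Z-enal 9 (not isolated)
Conditions: MnO2, CH2Cl2, rt; filter; then LiCl, DBU, MeCN (0.005 M), rt
Reagents that add atoms: none
Why: Activated MnO2 oxidises only the allylic alcohol, and the Z-enal is taken at once by the β-ketophosphonate carbanion in an intramolecular Horner–Wadsworth–Emmons reaction (LiCl/amine variant) that closes the seven-membered ring through C5=C6, the ring itself fixing the geometry of both double bonds and removing the epimeric centre at C5.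

Step 5
Reactants: 10 (8aS)-6,8a-dimethyl-2,7,8,8a-tetrahydroazulen-3(1H)-one
Product: 11 (3aR,8aR)-6,8a-dimethyl-2,3a,8,8a-tetrahydroazulen-3(1H)-one (trans ring fusion, 5α-H)
Conditions: KOtBu, t-BuOH/THF, 0 °C → rt; then inverse quench into cold aq. AcOH
Reagents that add atoms: none
Why: Equilibrating base should give the fully conjugated trienolate by loss of a C9 proton, and kinetic protonation at the α-carbon C5 deconjugates the system (as in the known deconjugation of steroidal 4,6-dien-3-ones through their extended enolates), the proton arriving on the face opposite the C1 methyl group and so setting the trans ring fusion.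

Step 6
Reactants: 11 (3aR,8aR)-6,8a-dimethyl-2,3a,8,8a-tetrahydroazulen-3(1H)-one
Product: 12 (3R,3aR,8aR)-6,8a-dimethyl-3-(propan-2-yl)-1,2,3,3a,8,8a-hexahydroazulen-3-ol (4β-OH, 5α-H)
Conditions: i-PrMgCl, CeCl3, THF, −78 °C; aq. NH4Cl
Reagents that add atoms: isopropylmagnesium chloride, CC(C)[Mg]Cl
Why: The organocerium reagent adds to the easily enolised β,γ-unsaturated ketone without deprotonating it (organocerium 1,2-addition) and should attack C4 from the α face, anti to the C1 methyl group and on the side of H-5, which gives the 4β-alcohol.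

Step 7
Reactants: 12 (3R,3aR,8aR)-6,8a-dimethyl-3-(propan-2-yl)-1,2,3,3a,8,8a-hexahydroazulen-3-ol
Product: 14 (3R,3aS,4S,7S,8aR)-6,8a-dimethyl-3-(propan-2-yl)-1,2,3,3a,4,7,8,8a-octahydroazulene-3,4,7-triol, via endoperoxide 13 (not isolated)
Conditions: O2, tetraphenylporphyrin, hν, CH2Cl2, −30 °C; then Zn, AcOH, 0 °C
Reagents that add atoms: oxygen, O=O
Why: Singlet oxygen adds across the s-cis C6=C7–C8=C9 diene in a [4+2] cycloaddition from the α face, opposite to the axial C1 methyl group (as in the known photooxygenation of steroidal 5,7-dienes), and reduction of the O–O bond gives the cis-6α,9α-diol, so C6 and C9 are set together by substrate control.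

Step 8
Reactants: 14 (3R,3aS,4S,7S,8aR)-6,8a-dimethyl-3-(propan-2-yl)-1,2,3,3a,4,7,8,8a-octahydroazulene-3,4,7-triol
Product: 15 (3R,3aS,4S,7S,8aR)-3,4-dihydroxy-6,8a-dimethyl-3-(propan-2-yl)-1,2,3,3a,4,7,8,8a-octahydroazulen-7-yl acetate
Conditions: Ac2O (1.1 equiv), pyridine, CH2Cl2, −20 → 0 °C
Reagents that add atoms: acetic anhydride, CC(=O)OC(C)=O
Why: Acetylation at low temperature (esterification) should take the C9 hydroxyl, flanked only by a CH2 group and the alkene carbon, in preference to the C6 hydroxyl, which is shielded by the C5 methine between two fully substituted carbons, and leaves the tertiary C4 hydroxyl untouched; no stereocentre changes.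

Step 9
Reactants: 15 (3R,3aS,4S,7S,8aR)-3,4-dihydroxy-6,8a-dimethyl-3-(propan-2-yl)-1,2,3,3a,4,7,8,8a-octahydroazulen-7-yl acetate; 16 4-acetoxybenzoyl chloride
Product: 17 (3R,3aS,4S,7S,8aR)-7-(acetyloxy)-3-hydroxy-6,8a-dimethyl-3-(propan-2-yl)-1,2,3,3a,4,7,8,8a-octahydroazulen-4-yl 4-(acetyloxy)benzoate
Conditions: Et3N, DMAP (cat.), CH2Cl2, rt → 40 °C
Reagents that add atoms: none
Why: DMAP-catalysed acylation with the acid chloride (nucleophilic acyl transfer) esterifies the remaining secondary C6 hydroxyl while the tertiary C4 hydroxyl does not react, and C6 keeps its configuration because only the O–H bond is broken.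

Step 10
Reactants: 17 (3R,3aS,4S,7S,8aR)-7-(acetyloxy)-3-hydroxy-6,8a-dimethyl-3-(propan-2-yl)-1,2,3,3a,4,7,8,8a-octahydroazulen-4-yl 4-(acetyloxy)benzoate
Product: 18 (3R,3aS,4S,7S,8aR)-7-(acetyloxy)-3-hydroxy-6,8a-dimethyl-3-(propan-2-yl)-1,2,3,3a,4,7,8,8a-octahydroazulen-4-yl 4-hydroxybenzoate (target)
Conditions: NH4OAc, MeOH/H2O, rt
Reagents that add atoms: none
Why: Aryl acetates are cleaved much faster than alkyl esters under NH4OAc-mediated methanolysis (chemoselective deacetylation of a phenolic acetate), so the phenol should be released while the allylic C9 acetate and the C6 benzoate stay intact.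

**Compound list**

1 | dimethyl (2-oxopropyl)phosphonate | CC(=O)CP(=O)(OC)OC | starting material
2 | 2-methyl-2-vinyloxirane (racemic) | CC1(C=C)CO1 | starting material
3 | dimethyl (5-hydroxy-5-methyl-2-oxohept-6-en-1-yl)phosphonate (racemic, not isolated) | COP(=O)(OC)CC(=O)CCC(C)(O)C=C | intermediate
4 | dimethyl [(2R)-2-ethenyl-2-methyl-5-oxocyclopentyl]phosphonate (both epimers at the phosphorus-bearing carbon) | C=C[C@@]1(C)CCC(=O)C1P(=O)(OC)OC | intermediate
5 | but-2-yn-1-ol | CC#CCO | starting material
6 | (2Z)-3-iodobut-2-en-1-ol | OC/C=C(C)\I | intermediate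
7 | dimethyl [(2S)-2-methyl-5-oxo-2-[2-(4,4,5,5-tetramethyl-1,3,2-dioxaborolan-2-yl)ethyl]cyclopentyl]phosphonate (not isolated) | CC1(C)OB(CC[C@@]2(C)CCC(=O)C2P(=O)(OC)OC)OC1(C)C | intermediate
8 | dimethyl [(2S)-2-[(3Z)-5-hydroxy-3-methylpent-3-en-1-yl]-2-methyl-5-oxocyclopentyl]phosphonate | OC/C=C(C)\CC[C@@]1(C)CCC(=O)C1P(=O)(OC)OC | intermediate
9 | dimethyl [(2S)-2-methyl-2-[(3Z)-3-methyl-5-oxopent-3-en-1-yl]-5-oxocyclopentyl]phosphonate (not isolated) | O=C/C=C(C)\CC[C@@]1(C)CCC(=O)C1P(=O)(OC)OC | intermediate
10 | (8aS)-6,8a-dimethyl-2,7,8,8a-tetrahydroazulen-3(1H)-one | C1C[C@@]2(C)CCC(=O)C2=CC=C1C | intermediate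
11 | (3aR,8aR)-6,8a-dimethyl-2,3a,8,8a-tetrahydroazulen-3(1H)-one (trans-fused, 5α-H) | C=1C[C@@]2(C)CCC(=O)[C@@H]2C=CC=1C | intermediate
12 | (3R,3aR,8aR)-6,8a-dimethyl-3-(propan-2-yl)-1,2,3,3a,8,8a-hexahydroazulen-3-ol (4β-OH, 5α-H) | C=1C[C@@]2(C)CC[C@@](O)(C(C)C)[C@@H]2C=CC=1C | intermediate
13 | 6,9-endoperoxide of 12, with the O–O bridge between C6 and C9 on the α face (4β-OH, 5α-H, not isolated) | O3[C@H]1C[C@@]2(C)CC[C@@](O)(C(C)C)[C@@H]2[C@@H](O3)C=C1C | intermediate
14 | (3R,3aS,4S,7S,8aR)-6,8a-dimethyl-3-(propan-2-yl)-1,2,3,3a,4,7,8,8a-octahydroazulene-3,4,7-triol (4β,6α,9α-triol) | O[C@H]1C[C@@]2(C)CC[C@@](O)(C(C)C)[C@@H]2[C@@H](O)C=C1C | intermediate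
15 | (3R,3aS,4S,7S,8aR)-3,4-dihydroxy-6,8a-dimethyl-3-(propan-2-yl)-1,2,3,3a,4,7,8,8a-octahydroazulen-7-yl acetate | CC(=O)O[C@H]1C[C@@]2(C)CC[C@@](O)(C(C)C)[C@@H]2[C@@H](O)C=C1C | intermediate
16 | 4-acetoxybenzoyl chloride | CC(=O)Oc1ccc(cc1)C(Cl)=O | starting material
17 | (3R,3aS,4S,7S,8aR)-7-(acetyloxy)-3-hydroxy-6,8a-dimethyl-3-(propan-2-yl)-1,2,3,3a,4,7,8,8a-octahydroazulen-4-yl 4-(acetyloxy)benzoate | CC(=O)O[C@H]1C[C@@]2(C)CC[C@@](O)(C(C)C)[C@@H]2[C@@H](OC(=O)c2ccc(OC(C)=O)cc2)C=C1C | intermediate
18 | (3R,3aS,4S,7S,8aR)-7-(acetyloxy)-3-hydroxy-6,8a-dimethyl-3-(propan-2-yl)-1,2,3,3a,4,7,8,8a-octahydroazulen-4-yl 4-hydroxybenzoate | CC(=O)O[C@H]1C[C@@]2(C)CC[C@@](O)(C(C)C)[C@@H]2[C@@H](OC(=O)c2ccc(O)cc2)C=C1C | target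

**Step count**

Total steps: 10. Longest linear sequence: 9 (steps 1 and 3 to 10); step 2 is a one-step side branch.

**Three steps most likely to fail**

1. Step 1 (key step). What may go wrong: the epoxide may be opened in the SN2′ sense. The ring closure may lose regiocontrol, either by attack of C5 on the unsubstituted allyl terminus C9 to give a cycloheptenone or by lasting O-alkylation. Facial discrimination of the π-allyl complex may be incomplete.
Fallback (sets out from 1 and 2, comes back at 4): the order of the two bond formations is reversed with known reactions. Palladium-catalysed asymmetric allylic alkylation of 2 with 1 as the pronucleophile (Pd2(dba)3·CHCl3, the same ligand, CH2Cl2, rt) should form C1–C5 first and give the branched alcohol dimethyl [(2S)-1-acetyl-2-(hydroxymethyl)-2-methylbut-3-en-1-yl]phosphonate F1. Oxidation with DMP (1,1,1-triacetoxy-1,1-dihydro-1,2-benziodoxol-3(1H)-one) should give the aldehyde dimethyl [(2S)-1-acetyl-2-formyl-2-methylbut-3-en-1-yl]phosphonate F2. Amine-catalysed intramolecular aldol condensation (pyrrolidine, AcOH) of the methyl ketone onto the aldehyde should close C2=C3 in the cyclopentenone dimethyl [(5S)-5-ethenyl-5-methyl-2-oxocyclopent-3-en-1-yl]phosphonate F3. Conjugate reduction with [(Ph3P)CuH]6, which leaves the vinyl group alone, should then give 4.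

2. Step 5. What may go wrong: protonation of the trienolate may occur at C7 or C9 instead of C5, the β,γ-unsaturated ketone may slip back into conjugation during work-up, and proton delivery to C5 may not be face-selective.
Fallback (sets out from 10, comes back at 11): the deconjugated ketone is trapped by reduction as soon as it forms. Enol acetylation of 10 (isopropenyl acetate, TsOH, reflux) should give the trienyl acetate (8aR)-6,8a-dimethyl-1,2,8,8a-tetrahydroazulen-3-yl acetate F4. NaBH4 in EtOH/THF at 0 °C should cleave the enol ester, let the released enolate be protonated at C5 and reduce the β,γ-unsaturated ketone before it can re-conjugate (known deconjugative borohydride reduction of steroidal dienol acetates), giving (3aR,8aR)-6,8a-dimethyl-1,2,3,3a,8,8a-hexahydroazulen-3-ol F5 as a mixture at the carbinol carbon. Oxidation with DMP buffered with NaHCO3 should return 11.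

3. Step 7. What may go wrong: singlet oxygen may react by the ene pathway at the allylic C–H bonds or add to the β face, and the diene may shift by 1,5-hydrogen migration before it is trapped.
Fallback (sets out from 12, comes back at 17): the two oxygens are introduced one after the other. Epoxidation of the more substituted C8=C9 double bond (mCPBA, NaHCO3, CH2Cl2, −20 °C) from the α face should give the vinyl epoxide 8α,9α-epoxide of 12 F6. Opening with 4-acetoxybenzoic acid under zerovalent palladium catalysis (Pd(PPh3)4, THF, 0 °C → rt) is a syn 1,4-addition through the π-allyl complex with double inversion; it should give (3R,3aS,4S,7S,8aR)-3,7-dihydroxy-6,8a-dimethyl-3-(propan-2-yl)-1,2,3,3a,4,7,8,8a-octahydroazulen-4-yl 4-(acetyloxy)benzoate F7, with the aroyl ester already on C6. Acetylation of the C9 hydroxyl (Ac2O, pyridine, DMAP) should then give 17.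

**Further compounds**

F1 | step 1 | dimethyl [(2S)-1-acetyl-2-(hydroxymethyl)-2-methylbut-3-en-1-yl]phosphonate | C=C[C@@](C(C(C)=O)P(=O)(OC)OC)(C)CO
F2 | step 1 | dimethyl [(2S)-1-acetyl-2-formyl-2-methylbut-3-en-1-yl]phosphonate | C=C[C@@](C(C(C)=O)P(=O)(OC)OC)(C)C=O
F3 | step 1 | dimethyl [(5S)-5-ethenyl-5-methyl-2-oxocyclopent-3-en-1-yl]phosphonate | C=C[C@@]1(C)C=CC(=O)C1P(=O)(OC)OC
F4 | step 5 | (8aR)-6,8a-dimethyl-1,2,8,8a-tetrahydroazulen-3-yl acetate | C=1C[C@@]2(C)CCC(OC(C)=O)=C2C=CC=1C
F5 | step 5 | (3aR,8aR)-6,8a-dimethyl-1,2,3,3a,8,8a-hexahydroazulen-3-ol (mixture at C3) | C=1C[C@@]2(C)CCC(O)[C@@H]2C=CC=1C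
F6 | step 7 | 8α,9α-epoxide of 12 (C8–C9 oxirane on the α face, C6=C7 retained, 4β-OH, 5α-H) | O3[C@H]1C[C@@]2(C)CC[C@@](O)(C(C)C)[C@@H]2C=C[C@]13C
F7 | step 7 | (3R,3aS,4S,7S,8aR)-3,7-dihydroxy-6,8a-dimethyl-3-(propan-2-yl)-1,2,3,3a,4,7,8,8a-octahydroazulen-4-yl 4-(acetyloxy)benzoate | O[C@H]1C[C@@]2(C)CC[C@@](O)(C(C)C)[C@@H]2[C@@H](OC(=O)c2ccc(OC(C)=O)cc2)C=C1C
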